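The numbers in the tables are simulated on assumed constants.

**Earlier runs.** Wednesday's run and Friday's run were my starting point, and I compared what each lost of its solid substrate in the first minute.

| setting | Wednesday's | Friday's | flask |
|---|---|---|---|
| solid substrate | 0.067 M | 0.15 M | 0.10 M |
| remark | run made earlier | run made earlier |  |
| time |  |  | 80 min |

| run | time / min | target / % | solid substrate / % |
|---|---|---|---|
| Wednesday's | 1.00 | 9.2 | 51.1 |
| Wednesday's | 4.00 | 26.5 | 0.5 |
| Wednesday's | 15.0 | 15.3 | 0.3 |
| Wednesday's | 60.0 | 5.0 | 0 |
| Friday's | 1.00 | 4.0 | 78.3 |
| Friday's | 4.00 | 16.9 | 27.2 |
| Friday's | 15.0 | 12.1 | 0.1 |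
| Friday's | 60.0 | 2.4 | 0 |

(scatter of a reading: 0.5 percentage points)

1. the best time, 80 min at the latest, for target
2. the amount of target, in percent of the solid substrate charged, at that time
3. earliest time at which at least nineteen twentieths of that best amount are there, in min
4. latest time at which they still are, in min

- solid substrate is a solid; its amount is given per volume of the solution
- at the start none of the solid substrate is in solution

**One number.** Wednesday's run lost 48.9 % of its charge and Friday's 21.7 %. Their ratio, 2.25, matched the inverse ratio of the charges, 2.24, so the same amount entered solution in both first minutes. For the new flask, the charge divided by that amount is 3.07. This clearing number says how many first minutes' intake the charge holds; it was 2.06 for Wednesday's run and 4.61 for Friday's. In both runs target had fallen by 15.0 min, when the solid substrate read 0.3 % in Wednesday's run and 0.1 % in Friday's, so I tied its peak to clearing.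

**Was it enough?** For 4.00 min in Friday's run, I reckoned 13.2 % left at a steady intake, but the reading was 27.2 %, more, so intake slowed in that run. With Friday's four-minute mean, I reckoned the flask clear at 3.66 min. Interpolating the highest readings along the number gave me 22.7 %.

**The forecast.** The forecast gave 24 % at 4.2 min, above my height, within 3.4 min to 5 min: target “peaks just after the solid disappears”.

**The flask.** The flask gave 24.5 % at 4.08 min, and the window asked for ran from 3.54 min to 5.05 min.

    starting material ⇌ target (K = 1.40, k = 0.0110 s⁻¹)
    target ⇌ isomer of the product (K = 0.820, k = 0.00600 s⁻¹)
    isomer of the product ⇌ starting material (k = 0.00440 s⁻¹)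
    solid substrate ⇌ starting material, rate k4*(cs4 - [starting material]) while solid is left; crystals form when [starting material] > cs4 (solubility = 0.0660 M, k = 0.0100 s⁻¹)
    2 starting material → homo dimer (k = 0.180 M⁻¹ s⁻¹)

**Rates compared.** In the flask, the path from two starting material to homo dimer used starting material at 0.71 of the forward rate of the path to target at 1.64 min, and at 0.068 at 80.0 min. The peak came at 1.33 times the clearing number in minutes, and the neighbour charged with 0.40 M, whose number is 12.3, higher than the flask's, reached 10.7 %.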